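I start from a one-step world, with one constant for the flasks below, and hand over the bench on that footing.

| flask | starting material | reagent | time |
|---|---|---|---|
| teal | 1.00 M | 1.00 M |  |
| red | 0.400 M | 0.400 M |  |
| amber | 1.50 M | 1.00 M |  |
| violet | 1.00 M | 1.50 M |  |
| ochre | 3.00 M | 0.500 M | 12 h |

- teal run (time / h: [target] / M): 0.68: 0.164; 2.1: 0.335; 4.0: 0.428; 6.3: 0.492; 9.0: 0.533; 12: 0.546
- red run (time / h: [target] / M): 0.68: 0.009; 2.1: 0.035; 4.0: 0.055; 6.3: 0.076; 9.0: 0.096; 12: 0.102
- amber run (time / h: [target] / M): 0.68: 0.226; 2.1: 0.430; 4.0: 0.542; 6.3: 0.616; 9.0: 0.648; 12: 0.673
- violet run (time / h: [target] / M): 0.68: 0.313; 2.1: 0.552; 4.0: 0.658; 6.3: 0.707; 9.0: 0.725; 12: 0.731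

(scatter of a reading: 0.003 M)

- Overall: starting material + reagent -> target.
- Constant volume, constant temperature.
- "The second partner" is reagent.
- An order is taken over about fifteen percent of the charge, up and down.

- how the opening rate goes with [reagent] round the charge of the teal run: the exponent of the rate at two percent of starting material gone to target
- how the opening rate goes with [starting material] round the charge of the teal run: the exponent of the rate at two percent of starting material gone to target (one fixed amount of target, the same in the runs compared)
- target in the ochre run at 12 h, as a share of the starting material charged

1. Orders, in logarithms: the first reading of amber over teal gives 0.791 for starting material, and violet over teal gives 1.59 for reagent. Amber has spent more of its reagent charge than teal by then, and so has violet, so both read low. I commit to one for starting material and two for reagent.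
2. Constant: with x the share of the teal charge turned, 1/(1−x)² − 1 = 2kt, and the first teal reading gives k = 0.317 /M²/h.
3. In the ochre flask, reagent is the limiting reagent, which caps target at 16.7 % of the starting material. I use the reagent clock, 1/(k × starting material charge × reagent charge), the hours in which half the reagent charge turns if starting material stays at its charge: 2.10 h. For 12 h, the clock puts the share of reagent turned at 0.851, or 14.2 % of the starting material.
4. At 12 h, the teal reading stands at 0.828 of what this law gives. Scaled by that, I expect 11.7 % from the ochre flask.
5. Keep the temperature unchanged: k was read at this temperature.

The forecast gives 1.95, 0.95 and 12.5 %, above my figure, and says: "All runs then stall faster than this law predicts."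

The ochre flask gives 12.8 %; round the teal charge the orders are 2.0 in reagent and 1.0 in starting material.

starting material + 2 reagent → target + reagent (0.3218 /M²/h); target + reagent → side product (0.01796 /M/h); starting material → decomposed substrate (0.04428 /h) The fit with the main steps alone forecasts 13.1 %. The result is 0.768 of the reagent charge, which the clock reads as 6.97 h of undisturbed running. The violet flask has the same product of charges as the ochre flask, so its clock from k is 2.10 h, and its reagent charge over its opening rate of 0.69 M/h gives 2.18 h.

All runs are simulated on assumed constants; the scatter is artificial.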